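**Remark on the chemistry:** the SMILES describes a 1,2-diarylethane, so the parent name is read as bibenzyl (3,3'-dihydroxy-2,6-bis(p-hydroxybenzyl)-5-methoxybibenzyl). Ring A locants used below: C1 ethylene bridge, C2 and C6 benzyl groups, C3 OH, C4 H, C5 OMe. Ring B is the 3-hydroxyphenyl ring; rings C and D are the 4-hydroxyphenyl rings on the C2 and C6 methylenes.

## Structural features

The target 18 is built from four benzene rings joined only by sp3 links. Ring A carries the ethylene bridge to ring B at C1, p-hydroxybenzyl groups (rings C and D) at C2 and C6, a hydroxyl at C3, a methoxyl at C5 and its only hydrogen at C4. There is no stereocentre, so the problem is regiochemistry on a pentasubstituted benzene. Stereocentres appear only in the saturated intermediates 10 to 14, where three adjacent sp3 carbons (ring A C6, C1, C2) are formed and later erased. The fragile parts are the four phenols and the two diarylmethane methylenes, which lie between the resorcinol-type ring A and a p-oxygenated ring and are prone to oxidation towards quinone methides. The real difficulty is to place three neighbouring carbon substituents (C6, C1, C2) in the right order and to tell the C3 hydroxyl from the C5 methoxyl, although ring A is otherwise symmetric about the C1–C4 axis. The key step uses exactly this symmetry: ring A is the dehydro form of a cyclohexane-1,3-dione with carbonyls at C3 and C5. That dione is symmetric, so its monomethyl enol ether has one constitution only, and the dione ring arises from an enone (C1 to C4) and a malonate (C5, C6) by forming C6–C1 and C4–C5.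

## Logic of the disconnections

18 ⇒ 17. The three phenolic O–CH2Ph bonds on rings B, C and D are cut. Benzyl ethers survive alkoxide, hydroxide, amide base and dilute acid, and one hydrogenolysis removes all three. The forward step must leave the diarylmethane C–C bonds and the aryl methyl ether intact, which is expected at ambient pressure and temperature.

17 ⇒ 14. No skeletal bond is cut; the C1=C2 unsaturation of ring A is removed and the phenol is written as its keto form. This turns the pentasubstituted benzene into a carbocycle that annulation can build. The forward dehydrogenation must not touch the p-alkoxybenzyl methylenes or the electron-rich phenol formed. For that reason a hydride-abstracting quinone is set aside in favour of a silyl enol ether and divalent palladium.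

14 ⇒ 13. The C5–O bond of the enol ether is cut. With the methyl group gone, the C3 and C5 carbonyls are equivalent by the mirror plane through C1 and C4, so the OH/OMe distinction is no longer a selectivity problem. The forward step must stop at the monoether, which a vinylogous ester does.

13 ⇒ 11. The C6–CO2Me bond is put back. The ester is the second acyl group that the ring closure needed and is then surplus. The forward step must hydrolyse a hindered ester without opening the β-diketone; decarboxylation of the resulting β-keto acid is easy.

11 ⇒ 7 + 9. The C4–C5 and C6–C1 bonds are cut. Ring A divides into a four-carbon unit (C1 to C4, already carrying the C2 benzyl group and the bridge) and a two-carbon unit (C5, C6, carrying the other benzyl group). The forward step asks a tertiary carbanion to add to an α-branched enone; the direction of ring closure is enforced by ring size.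

9 ⇒ 8 + 5. The bond from C6 to its benzylic methylene is cut; a plain malonate monoalkylation is required.

7 ⇒ 6 + 3. The C1=C2 double bond of the enone is cut. An olefination fixes the position of the double bond and of the branch without ambiguity. An acid-mediated crossed aldol of a methyl ketone with this enolisable aldehyde could not guarantee that and would expose the benzyl ethers to strong acid. Geometry is not critical, since both isomers would converge in the annulation.

6 ⇒ 4 + 5. The bond from C2 to its benzylic methylene is cut, so both benzyl groups come from the same 5.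

3 ⇒ 2 ⇒ 1. No skeletal bond is cut. The aldehyde comes from partial reduction of an ester, and the ester and ether come from one double benzylation.

## Other disconnections considered

Alternative 1: The cut is at the two bonds between the benzylic carbons on C2 and C6 and rings C and D. This leaves 3-[2-(3,5-dimethoxy-2,6-dimethylphenyl)ethyl]phenyl pivalate A1, in which both positions are still methyl groups.
- Forward key step: A1 would be electrolysed at constant current at a carbon anode in a fluorinated alcohol, so that both methyl groups become benzylic fluoroalkyl ethers (bis-ether A2). A catalytic strong acid would then ionise these ethers in the presence of phenol A3 to give the doubly para-benzylated product A4.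
- In favour: ring A stays aromatic throughout, no stereoisomer mixtures arise, no late dehydrogenation is needed, and two C–C bonds form in one pot. On these points and on step count the alternative is the better one. The end game could be a single dealkylation, since cleavage of the pivalate and of one of two equivalent methyl ethers would lead to 18.
- Against: the radical cation of the electron-rich ring A offers three benzylic sites (two methyls and the C1 bridge methylene), and both methyls must react completely. The free C4 position between two methoxyls can trap the benzylic cation and give oligomers. A3 can react ortho as well as para, twice. The final mono-demethylation is still a selective dealkylation.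
- Comparison: the chosen plan is longer, but its connectivity is dictated by ring size and its oxygen differentiation is automatic. The alternative rests on site selectivity among similar C–H bonds.

Alternative 2: The cut is at the C1–C2 bond of ring A. This leads to the open-chain triketone (8E)-6-[4-(benzyloxy)benzyl]-1-[4-(benzyloxy)phenyl]-9-[3-(benzyloxy)phenyl]non-8-ene-3,5,7-trione A5.
- Forward key step: aqueous methanolic alkali would add the terminal methylene carbon to the cinnamoyl carbonyl; loss of water and enolisation would give the resorcinol A6.
- In favour: the ring aromatises by dehydration with no oxidant, which is better than the chosen plan in redox terms. The cinnamoyl end has no α-hydrogen, so only one six-membered aldol is possible. The styryl double bond would be reduced in the same hydrogenation that removes the benzyl ethers.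
- Against: A5 needs two different benzyl groups placed on a triketone with two similar doubly activated positions. O-cyclisation to pyranones and conjugate additions to the enone compete with the aldol. A6 is a symmetric resorcinol, so the methyl ether would have to come from a statistical monomethylation.
- Comparison: step count would be similar at best. The chosen plan is superior on the OH/OMe problem and on access to the precursor, and inferior on oxidation-state economy.

Alternative 3: The cuts are at C6–C1 and C2–C3. The partners are the diene {[5-[4-(benzyloxy)phenyl]-1,3-dimethoxypenta-1,3-dien-1-yl]oxy}trimethylsilane A7 and the ynone 1-[4-(benzyloxy)phenyl]-5-[3-(benzyloxy)phenyl]pent-2-yn-1-one A8.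
- Forward key step: a Diels–Alder addition followed by loss of methanol on acidic work-up would give the benzophenone A9.
- In favour: the polarity of both partners fixes the regiochemistry. The ring arrives at the aromatic oxidation level, which is better than the chosen plan. OH and OMe are differentiated from the start, which equals the chosen plan. If the diaryl ketone could be hydrogenolysed together with the benzyl ethers, the step count would be equal or lower.
- Against: A7 is substituted at its reacting terminus, is sensitive to hydrolysis and exists as geometric isomers. A8 is an internal, β-alkylated and therefore sluggish dienophile. A stepwise conjugate addition might stop at an open-chain adduct. The extra carbonyl must be reduced to a methylene next to a free phenol.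
- Comparison: the chosen plan uses a more ordinary ring-forming step and pays for it with a late dehydrogenation.

Key step: step 6

## Route

Step 1
Reactants: 1 3-(3-hydroxyphenyl)propanoic acid
Product: 2 benzyl 3-[3-(benzyloxy)phenyl]propanoate
Conditions: BnBr (2.4 equiv), K2CO3, DMF, 60 °C
Reagents that add atoms: benzyl bromide, BrCc1ccccc1
Why: Williamson etherification of the phenoxide and alkylation of the carboxylate, both fast SN2 reactions with a benzylic bromide in DMF; no other nucleophilic site is present.

Step 2
Reactants: 2 benzyl 3-[3-(benzyloxy)phenyl]propanoate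
Product: 3 3-[3-(benzyloxy)phenyl]propanal
Conditions: i-Bu2AlH (1.05 equiv), CH2Cl2, −78 °C; MeOH, then aq. KNaC4H4O6
Reagents that add atoms: none
Why: Partial reduction of an ester with i-Bu2AlH; the aluminium hemiacetal is stable at −78 °C and releases the aldehyde only on work-up, and the aryl benzyl ether is inert to hydride.

Step 3
Reactants: 4 dimethyl (2-oxopropyl)phosphonate; 5 4-(benzyloxy)benzyl chloride
Product: 6 dimethyl {1-[4-(benzyloxy)phenyl]-3-oxobutan-2-yl}phosphonate (racemic)
Conditions: NaH, THF–DMF, 0 °C; then 5, NaI (cat.), rt to 50 °C
Reagents that add atoms: none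
Why: C-alkylation of the stabilised β-ketophosphonate anion at the carbon between P=O and C=O by SN2 on a reactive benzylic chloride; a slight excess of 4 should suppress dialkylation.

Step 4
Reactants: 6 dimethyl {1-[4-(benzyloxy)phenyl]-3-oxobutan-2-yl}phosphonate; 3 3-[3-(benzyloxy)phenyl]propanal
Product: 7 (E)-3-[4-(benzyloxy)benzyl]-6-[3-(benzyloxy)phenyl]hex-3-en-2-one
Conditions: NaH, THF, 0 °C (preformed anion); then 3 added slowly, 0 °C to rt
Reagents that add atoms: none
Why: Horner–Wadsworth–Emmons olefination of an α-branched β-ketophosphonate with an unhindered aliphatic aldehyde; the acetyl group should end up trans to the chain (E), and a minor Z isomer would be harmless because both converge in step 6.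

Step 5
Reactants: 8 dimethyl malonate; 5 4-(benzyloxy)benzyl chloride
Product: 9 dimethyl 2-[4-(benzyloxy)benzyl]malonate
Conditions: NaH, 8 (2 equiv), THF–DMF, 0 °C; then 5, NaI (cat.), rt to 50 °C
Reagents that add atoms: none
Why: Malonic ester alkylation by SN2; the excess of 8 limits dialkylation and can be distilled off.

Step 6
Reactants: 7 (E)-3-[4-(benzyloxy)benzyl]-6-[3-(benzyloxy)phenyl]hex-3-en-2-one; 9 dimethyl 2-[4-(benzyloxy)benzyl]malonate
Product: 11 methyl 1,5-bis[4-(benzyloxy)benzyl]-6-{2-[3-(benzyloxy)phenyl]ethyl}-2,4-dioxocyclohexane-1-carboxylate (mixture of diastereomers), via Michael adduct 10 (not isolated)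
Conditions: NaOMe (1.5 equiv), MeOH (concentrated), reflux; then cold 1 M HCl
Reagents that add atoms: none
Why: Methoxide deprotonates 9, and the tertiary malonate anion adds reversibly to the β-carbon of 7 (ring A C6–C1 bond) to give the enolate of 10. Proton exchange through methanol relocates the enolate to the methyl group, which attacks one ester carbonyl (C4–C5 bond) and expels methoxide. The β-diketone formed is deprotonated at once at C4, and this acid–base step is the sink that draws the crowded conjugate-addition equilibrium (quaternary C6 beside tertiary C1) forward. The closest known reaction type is the Michael–Claisen (dimedone-type) annulation of enones with malonic esters. The ring closes in the 6-(enolendo)-exo-trig mode, which is favoured. Three sp3 centres arise (C6 and C1 in the conjugate addition, C2 on protonation); nothing controls them and nothing needs to, because steps 7 and 9 remove all three. The step needs 1,4- rather than 1,2-addition and acylation from the methyl enolate alone; the soft, reversibly adding malonate anion secures the first and ring size secures the second, since the methine enolate could only close a four-membered ring. Deconjugation of 7 by methoxide is reversible and returns material to the productive path.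

Step 7
Reactants: 11 methyl 1,5-bis[4-(benzyloxy)benzyl]-6-{2-[3-(benzyloxy)phenyl]ethyl}-2,4-dioxocyclohexane-1-carboxylate
Product: 13 4,6-bis[4-(benzyloxy)benzyl]-5-{2-[3-(benzyloxy)phenyl]ethyl}cyclohexane-1,3-dione (mixture of diastereomers), via keto acid 12 (not isolated)
Conditions: 2 M NaOH, MeOH–THF, reflux; then 2 M HCl to pH 2–3, 60 °C
Reagents that add atoms: none
Why: Saponification while the 1,3-dione is held as its enolate and thereby shielded from retro-Claisen cleavage; on acidification the β-keto acid 12 loses CO2 through the usual cyclic transition state. The C6 stereocentre disappears and the dione becomes constitutionally symmetric.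

Step 8
Reactants: 13 4,6-bis[4-(benzyloxy)benzyl]-5-{2-[3-(benzyloxy)phenyl]ethyl}cyclohexane-1,3-dione
Product: 14 4,6-bis[4-(benzyloxy)benzyl]-5-{2-[3-(benzyloxy)phenyl]ethyl}-3-methoxycyclohex-2-en-1-one (mixture of diastereomers)
Conditions: MeOH, TsOH·H2O (cat.), 3 Å molecular sieves, reflux
Reagents that add atoms: methanol, CO
Why: Acid-catalysed enol etherification of a cyclic 1,3-dione (vinylogous Fischer esterification); the two carbonyls are equivalent, so only one constitution can form, and the vinylogous ester does not react a second time.

Step 9
Reactants: 14 4,6-bis[4-(benzyloxy)benzyl]-5-{2-[3-(benzyloxy)phenyl]ethyl}-3-methoxycyclohex-2-en-1-one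
Product: 17 2,4-bis[4-(benzyloxy)benzyl]-3-{2-[3-(benzyloxy)phenyl]ethyl}-5-methoxyphenol, via silyl dienol ether 15 (not isolated), via cyclohexadienone 16 (not isolated)
Conditions: LiN(i-Pr)2, THF, −78 °C; Me3SiCl, −78 to 0 °C; solvent exchange; Pd(OAc)2 (1.1 equiv), MeCN, rt
Reagents that add atoms: none
Why: Kinetic deprotonation of the vinylogous ester at its α′ carbon (ring A C2) and O-silylation give the cross-conjugated silyl dienol ether 15; divalent palladium adds to it and β-hydride elimination of the C1 hydrogen gives dienone 16 (Saegusa–Ito oxidation), which tautomerises to the phenol. The oxidant does not abstract hydride, so the p-alkoxybenzyl methylenes and the electron-rich product should be left alone. If elimination takes a benzylic hydrogen instead, the palladium hydride can re-add, and the aromatic compound is the thermodynamic sink.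

Step 10
Reactants: 17 2,4-bis[4-(benzyloxy)benzyl]-3-{2-[3-(benzyloxy)phenyl]ethyl}-5-methoxyphenol
Product: 18 2,4-bis(4-hydroxybenzyl)-3-[2-(3-hydroxyphenyl)ethyl]-5-methoxyphenol (3,3'-dihydroxy-2,6-bis(p-hydroxybenzyl)-5-methoxybibenzyl)
Conditions: H2 (1 atm), 10% Pd/C, EtOAc–MeOH, rt
Reagents that add atoms: none
Why: Hydrogenolysis of three aryl benzyl ethers over Pd/C; diarylmethane and bibenzyl C–C bonds and the aryl methyl ether are not cleaved under these mild conditions.

## Compound list

1 | 3-(3-hydroxyphenyl)propanoic acid | OC(=O)CCc1cccc(O)c1 | starting material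
2 | benzyl 3-[3-(benzyloxy)phenyl]propanoate | O=C(CCc1cccc(OCc2ccccc2)c1)OCc1ccccc1 | intermediate
3 | 3-[3-(benzyloxy)phenyl]propanal | O=CCCc1cccc(OCc2ccccc2)c1 | intermediate
4 | dimethyl (2-oxopropyl)phosphonate | COP(=O)(CC(C)=O)OC | starting material
5 | 4-(benzyloxy)benzyl chloride | ClCc1ccc(OCc2ccccc2)cc1 | starting material
6 | dimethyl {1-[4-(benzyloxy)phenyl]-3-oxobutan-2-yl}phosphonate (racemic) | COP(=O)(OC)C(Cc1ccc(OCc2ccccc2)cc1)C(C)=O | intermediate
7 | (E)-3-[4-(benzyloxy)benzyl]-6-[3-(benzyloxy)phenyl]hex-3-en-2-one | CC(=O)/C(Cc1ccc(OCc2ccccc2)cc1)=C/CCc1cccc(OCc2ccccc2)c1 | intermediate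
8 | dimethyl malonate | COC(=O)CC(=O)OC | starting material
9 | dimethyl 2-[4-(benzyloxy)benzyl]malonate | COC(=O)C(Cc1ccc(OCc2ccccc2)cc1)C(=O)OC | intermediate
10 | dimethyl 2-[4-(benzyloxy)benzyl]-2-{4-[4-(benzyloxy)benzyl]-1-[3-(benzyloxy)phenyl]-5-oxohexan-3-yl}malonate (diastereomer mixture, not isolated) | COC(=O)C(Cc1ccc(OCc2ccccc2)cc1)(C(=O)OC)C(CCc1cccc(OCc2ccccc2)c1)C(Cc1ccc(OCc2ccccc2)cc1)C(C)=O | intermediate
11 | methyl 1,5-bis[4-(benzyloxy)benzyl]-6-{2-[3-(benzyloxy)phenyl]ethyl}-2,4-dioxocyclohexane-1-carboxylate (diastereomer mixture) | COC(=O)C1(Cc2ccc(OCc3ccccc3)cc2)C(=O)CC(=O)C(Cc2ccc(OCc3ccccc3)cc2)C1CCc1cccc(OCc2ccccc2)c1 | intermediate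
12 | 1,5-bis[4-(benzyloxy)benzyl]-6-{2-[3-(benzyloxy)phenyl]ethyl}-2,4-dioxocyclohexane-1-carboxylic acid (diastereomer mixture, not isolated) | OC(=O)C1(Cc2ccc(OCc3ccccc3)cc2)C(=O)CC(=O)C(Cc2ccc(OCc3ccccc3)cc2)C1CCc1cccc(OCc2ccccc2)c1 | intermediate
13 | 4,6-bis[4-(benzyloxy)benzyl]-5-{2-[3-(benzyloxy)phenyl]ethyl}cyclohexane-1,3-dione (diastereomer mixture) | O=C1CC(=O)C(Cc2ccc(OCc3ccccc3)cc2)C(CCc2cccc(OCc3ccccc3)c2)C1Cc1ccc(OCc2ccccc2)cc1 | intermediate
14 | 4,6-bis[4-(benzyloxy)benzyl]-5-{2-[3-(benzyloxy)phenyl]ethyl}-3-methoxycyclohex-2-en-1-one (diastereomer mixture) | COC1=CC(=O)C(Cc2ccc(OCc3ccccc3)cc2)C(CCc2cccc(OCc3ccccc3)c2)C1Cc1ccc(OCc2ccccc2)cc1 | intermediate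
15 | {[1,5-bis[4-(benzyloxy)benzyl]-6-{2-[3-(benzyloxy)phenyl]ethyl}-4-methoxycyclohexa-1,3-dien-2-yl]oxy}trimethylsilane (diastereomer mixture, not isolated) | COC1=CC(O[Si](C)(C)C)=C(Cc2ccc(OCc3ccccc3)cc2)C(CCc2cccc(OCc3ccccc3)c2)C1Cc1ccc(OCc2ccccc2)cc1 | intermediate
16 | 4,6-bis[4-(benzyloxy)benzyl]-5-{2-[3-(benzyloxy)phenyl]ethyl}-3-methoxycyclohexa-2,5-dien-1-one (racemic, not isolated) | COC1=CC(=O)C(Cc2ccc(OCc3ccccc3)cc2)=C(CCc2cccc(OCc3ccccc3)c2)C1Cc1ccc(OCc2ccccc2)cc1 | intermediate
17 | 2,4-bis[4-(benzyloxy)benzyl]-3-{2-[3-(benzyloxy)phenyl]ethyl}-5-methoxyphenol | COc1cc(O)c(Cc2ccc(OCc3ccccc3)cc2)c(CCc2cccc(OCc3ccccc3)c2)c1Cc1ccc(OCc2ccccc2)cc1 | intermediate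
18 | 2,4-bis(4-hydroxybenzyl)-3-[2-(3-hydroxyphenyl)ethyl]-5-methoxyphenol | COc1cc(O)c(Cc2ccc(O)cc2)c(CCc2cccc(O)c2)c1Cc1ccc(O)cc1 | target

## Step count and least certain steps

Total step count: 10. Longest linear sequence: 8 steps (steps 1, 2, 4, 6, 7, 8, 9, 10).

**Step 6 (key step).** The conjugate addition joins a fully substituted carbon to a branched one, so the equilibrium may lie on the side of 7 and 9. Retro-Michael cleavage could then outrun the Claisen closure while base slowly consumes 7 by self-condensation. The fallback sets out from 7 and 8 and returns at 11. The annulation is run with the unsubstituted malonate 8 (NaOMe, MeOH, reflux), whose secondary carbanion adds far more readily, to give methyl 5-[4-(benzyloxy)benzyl]-6-{2-[3-(benzyloxy)phenyl]ethyl}-2,4-dioxocyclohexane-1-carboxylate F1. Its dianion (LiN(i-Pr)2, 2.2 equiv, THF, −78 to 0 °C) is then benzylated with 5 at the ester-bearing carbon, which is the last-formed and most nucleophilic site. This gives 11 with the quaternary centre made by alkylation instead of conjugate addition.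

**Step 9.** Three things may go wrong: incomplete deprotonation of the hindered α′ methine, hydrolysis of the silyl ether back to 14, and β-hydride elimination towards the exocyclic benzylic hydrogen, which would stall at a cross-conjugated benzylidene isomer. The fallback sets out from 14 and returns at 18. Heterogeneous dehydrogenation (10% Pd/C, refluxing mesitylene, under N2) needs no enolate and equilibrates double-bond isomers into the aromatic sink. The benzyl ethers act as internal hydrogen acceptors, so the crude product is 17 mixed with partly debenzylated congeners. All of these converge on 18 when the mixture is put through the conditions of step 10.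

**Step 7.** Hydroxide may attack the neopentyl-type ester too slowly, and prolonged heating in base invites ring opening by retro-Claisen cleavage. The fallback sets out from 11 and returns at 13: a Krapcho dealkoxycarbonylation (LiCl, DMSO–H2O, 140 °C), in which chloride attacks the unhindered methyl carbon instead of the shielded carbonyl and the carboxylate loses CO2 in the same pot.

**Step 4.** The α-branched phosphonate anion may add sluggishly, leaving time for self-aldol condensation of the enolisable aldehyde. The fallback sets out from 3 and returns at 7. 4-(4-Hydroxyphenyl)butan-2-one F2 is benzylated (BnBr, K2CO3, acetone) to 4-[4-(benzyloxy)phenyl]butan-2-one F3. F3 is then condensed with 3 under acid (dry HCl, AcOH, 0 °C to rt); under these conditions the methyl ketone reacts through its more substituted enol, at the methylene, and dehydration gives 7.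

**Step 2.** Collapse of the aluminium hemiacetal before the quench would lead to over-reduction, and the aldehyde would then be contaminated with the alcohol. The fallback sets out from 2 and returns at 3: full reduction (LiAlH4, THF, 0 °C) to 3-[3-(benzyloxy)phenyl]propan-1-ol F4, followed by oxidation with TEMPO (cat.) and PhI(OAc)2 in CH2Cl2.

## Further compounds

F1 | step 6 | methyl 5-[4-(benzyloxy)benzyl]-6-{2-[3-(benzyloxy)phenyl]ethyl}-2,4-dioxocyclohexane-1-carboxylate (diastereomer mixture) | COC(=O)C1C(=O)CC(=O)C(Cc2ccc(OCc3ccccc3)cc2)C1CCc1cccc(OCc2ccccc2)c1
F0 | step 9 | none | none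
F0 | step 7 | none | none
F2 | step 4 | 4-(4-hydroxyphenyl)butan-2-one | CC(=O)CCc1ccc(O)cc1
F3 | step 4 | 4-[4-(benzyloxy)phenyl]butan-2-one | CC(=O)CCc1ccc(OCc2ccccc2)cc1
F4 | step 2 | 3-[3-(benzyloxy)phenyl]propan-1-ol | OCCCc1cccc(OCc2ccccc2)c1
A1 | alternative 1 | 3-[2-(3,5-dimethoxy-2,6-dimethylphenyl)ethyl]phenyl pivalate | COc1cc(OC)c(C)c(CCc2cccc(OC(=O)C(C)(C)C)c2)c1C
A2 | alternative 1 | 3-{2-[2,6-bis{[(1,1,1,3,3,3-hexafluoropropan-2-yl)oxy]methyl}-3,5-dimethoxyphenyl]ethyl}phenyl pivalate | COc1cc(OC)c(COC(C(F)(F)F)C(F)(F)F)c(CCc2cccc(OC(=O)C(C)(C)C)c2)c1COC(C(F)(F)F)C(F)(F)F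
A3 | alternative 1 | phenol | Oc1ccccc1
A4 | alternative 1 | 3-{2-[2,6-bis(4-hydroxybenzyl)-3,5-dimethoxyphenyl]ethyl}phenyl pivalate | COc1cc(OC)c(Cc2ccc(O)cc2)c(CCc2cccc(OC(=O)C(C)(C)C)c2)c1Cc1ccc(O)cc1
A5 | alternative 2 | (8E)-6-[4-(benzyloxy)benzyl]-1-[4-(benzyloxy)phenyl]-9-[3-(benzyloxy)phenyl]non-8-ene-3,5,7-trione | O=C(CCc1ccc(OCc2ccccc2)cc1)CC(=O)C(Cc1ccc(OCc2ccccc2)cc1)C(=O)/C=C/c1cccc(OCc2ccccc2)c1
A6 | alternative 2 | 4,6-bis[4-(benzyloxy)benzyl]-5-{(E)-2-[3-(benzyloxy)phenyl]ethenyl}benzene-1,3-diol | Oc1cc(O)c(Cc2ccc(OCc3ccccc3)cc2)c(/C=C/c2cccc(OCc3ccccc3)c2)c1Cc1ccc(OCc2ccccc2)cc1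
A7 | alternative 3 | {[5-[4-(benzyloxy)phenyl]-1,3-dimethoxypenta-1,3-dien-1-yl]oxy}trimethylsilane (mixture of geometric isomers) | COC(O[Si](C)(C)C)=CC(OC)=CCc1ccc(OCc2ccccc2)cc1
A8 | alternative 3 | 1-[4-(benzyloxy)phenyl]-5-[3-(benzyloxy)phenyl]pent-2-yn-1-one | O=C(C#CCCc1cccc(OCc2ccccc2)c1)c1ccc(OCc2ccccc2)cc1
A9 | alternative 3 | {3-[4-(benzyloxy)benzyl]-2-{2-[3-(benzyloxy)phenyl]ethyl}-6-hydroxy-4-methoxyphenyl}[4-(benzyloxy)phenyl]methanone | COc1cc(O)c(C(=O)c2ccc(OCc3ccccc3)cc2)c(CCc2cccc(OCc3ccccc3)c2)c1Cc1ccc(OCc2ccccc2)cc1
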